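**Retrosynthetic overview**

1. The six-membered ring is never built: it is the ring of m-xylene. Birch reduction gives achiral 1,5-dimethylcyclohexa-1,4-diene, whose two trisubstituted alkenes map onto the C(Me)Cl–CHCl and C(Me)(bromovinyl)–CHBr pairs.
2. All four stereocentres are traced back to C–O bonds. Each alkene becomes an epoxide (asymmetric Shi epoxidation, the first fixing absolute configuration), and every epoxide C–O bond is later replaced with inversion, so Cl, Cl, Br and the vinyl group end up on one ring face.
3. First epoxide: C–C disconnection at the quaternary carbon (tertiary-selective alkynyl opening, trans), then CH–OH to CH–Br with inversion.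
4. Second epoxide: one-flask double inversion to the cis-dichloride.
5. The (E)-bromovinyl group comes from a terminal alkyne. Ring order: cyclohexane from the arene (step 1), first oxirane (made in step 2, opened in step 3), second oxirane (made in step 5, opened in step 6).

Assumption: the D-fructose-derived Shi ketone attacks a 1-methylcyclohexene-type alkene from the same face as in its 1-phenylcyclohexene to (R,R)-oxide precedent. The target is read as (1S,2S,4R,5S)-2-bromo-1-[(E)-2-bromoethenyl]-4,5-dichloro-1,5-dimethylcyclohexane, with both Cl, the Br and the bromovinyl group on one face.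

**Step 1**
Reactants: 1 m-xylene (1,3-dimethylbenzene)
Product: 2 1,5-dimethylcyclohexa-1,4-diene
Conditions: Li, NH3 (l), t-BuOH, THF, −78 to −33 °C; then NH4Cl
Reagents that add atoms: none
Why: Birch reduction protonates the unsubstituted 2- and 5-positions, leaving both methyl groups on the skipped double bonds; no stereocentre is formed.

**Step 2**
Reactants: 2 1,5-dimethylcyclohexa-1,4-diene (1.5 equiv relative to oxidant)
Product: 3 (1S,6R)-1,3-dimethyl-7-oxabicyclo[4.1.0]hept-3-ene
Conditions: D-fructose-derived Shi ketone (1,2:4,5-di-O-isopropylidene-β-D-erythro-2,3-hexodiulo-2,6-pyranose, 30 mol %), KHSO5 (as the 2KHSO5·KHSO4·K2SO4 triple salt), K2CO3, Bu4NHSO4, MeCN–CH2(OMe)2 / aq. Na2B4O7–Na2EDTA buffer (pH 10.5), −5 °C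
Reagents that add atoms: potassium peroxymonosulfate KHSO5, [K+].[O-]S(=O)(=O)OO
Why: Shi asymmetric epoxidation (chiral dioxirane, spiro transition state) sets both oxirane stereocentres, because the two alkenes of 2 are related by the in-plane C2 axis and the catalyst-preferred face of either gives the same (1S,6R)-epoxide, while limiting oxidant with excess cheap 2 suppresses bis-epoxide; this C–O bond formation fixes the absolute configuration for the whole route.

**Step 3**
Reactants: 3 (1S,6R)-1,3-dimethyl-7-oxabicyclo[4.1.0]hept-3-ene; 4 trimethyl{[(4-methylphenyl)sulfonyl]ethynyl}silane (p-tolyl 2-(trimethylsilyl)ethynyl sulfone, 2 equiv)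
Product: 6 (1R,6S)-6-ethynyl-4,6-dimethylcyclohex-3-en-1-ol, via trimethylsilyl alkyne carbinol 5 (not isolated)
Conditions: Cp2TiCl2 (20 mol %), Zn dust, 2,4,6-collidine·HCl, THF, rt; then K2CO3 (cat.), MeOH, rt
Reagents that add atoms: 4 trimethyl{[(4-methylphenyl)sulfonyl]ethynyl}silane, Cc1ccc(cc1)S(=O)(=O)C#C[Si](C)(C)C (its C≡C unit stays in 6; its SiMe3 group is carried only in 5)
Why: Proposed new method: titanocene-catalysed radical alkynylation of an epoxide, in which Cp2TiCl (trivalent titanium, from Cp2TiCl2 and Zn) cleaves the more substituted C–O bond of 3 homolytically to the tertiary β-titanoxy radical, which adds to the sulfonyl-bearing carbon of 4 and expels a p-toluenesulfonyl radical (reduced by a second Cp2TiCl, with collidinium chloride cleaving the Ti–O and Ti–sulfinate bonds to turn the metal over), so the new C–C bond forms at the tertiary carbon anti to the bulky Cp2ClTi–O group and gives the trans quaternary alkynyl carbinol without any carbocation (no hydride shift, no aromatisation); the closest known reactions are the titanocene-mediated reductive epoxide opening–Giese addition (Nugent–RajanBabu, Gansäuer) and radical alkynylation with alkynyl sulfones, and K2CO3/MeOH then removes the silyl group in the same operation.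

**Step 4**
Reactants: 6 (1R,6S)-6-ethynyl-4,6-dimethylcyclohex-3-en-1-ol
Product: 7 (4S,5S)-4-bromo-5-ethynyl-1,5-dimethylcyclohex-1-ene
Conditions: CBr4, P(n-C8H17)3, toluene, 70 °C
Reagents that add atoms: carbon tetrabromide, BrC(Br)(Br)Br
Why: Appel-type deoxybromination, in which bromide displaces the alkoxyphosphonium by SN2 with inversion so that Br becomes cis to the ethynyl group; the slim ethynyl group and the flattened cyclohexene ring ease the neopentyl-like displacement, and the non-basic medium limits elimination.

**Step 5**
Reactants: 7 (4S,5S)-4-bromo-5-ethynyl-1,5-dimethylcyclohex-1-ene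
Product: 8 (1R,3S,4S,6S)-4-bromo-3-ethynyl-1,3-dimethyl-7-oxabicyclo[4.1.0]heptane
Conditions: enantiomeric Shi ketone (L-series, from L-sorbose, 30 mol %), KHSO5 (as the triple salt), K2CO3, Bu4NHSO4, MeCN–CH2(OMe)2 / aq. Na2B4O7–Na2EDTA buffer (pH 10.5), 0 °C
Reagents that add atoms: potassium peroxymonosulfate KHSO5, [K+].[O-]S(=O)(=O)OO
Why: Shi epoxidation under reagent control, in which the enantiomeric ketone delivers oxygen to the face anti to Br and ethynyl, which is also the sterically favoured face (the axial ethynyl shields the other), so catalyst and substrate are matched; the minor enantiomer carried from step 2 is mismatched and is diverted to a separable diastereomer.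

**Step 6**
Reactants: 8 (1R,3S,4S,6S)-4-bromo-3-ethynyl-1,3-dimethyl-7-oxabicyclo[4.1.0]heptane
Product: 9 (1S,2S,4R,5S)-2-bromo-4,5-dichloro-1-ethynyl-1,5-dimethylcyclohexane
Conditions: Ph3PCl2, toluene, 0 to 80 °C
Reagents that add atoms: dichlorotriphenylphosphorane, ClP(Cl)(c1ccccc1)(c1ccccc1)c1ccccc1
Why: Deoxygenative dichlorination of an epoxide, in which chloride opens the phosphorus-activated oxirane at the tertiary carbon with inversion (trans-diaxial, Markovnikov) and a second chloride displaces Ph3P=O from the secondary carbon with inversion, so both C–Cl bonds lie on the face opposite the former oxygen, cis to each other and to Br and ethynyl.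

**Step 7**
Reactants: 9 (1S,2S,4R,5S)-2-bromo-4,5-dichloro-1-ethynyl-1,5-dimethylcyclohexane
Product: 11 (1S,2S,4R,5S)-2-bromo-1-[(E)-2-bromoethenyl]-4,5-dichloro-1,5-dimethylcyclohexane, via alkenylzirconocene chloride 10 (not isolated)
Conditions: Cp2Zr(H)Cl, THF, rt; then NBS, 0 °C; 1 M HCl work-up
Reagents that add atoms: N-bromosuccinimide, O=C1CCC(=O)N1Br; zirconocene chloride hydride Cp2Zr(H)Cl, [H][Zr](Cl)(C1C=CC=C1)C1C=CC=C1 (adds H to 11; its Zr is carried only in 10)
Why: Hydrozirconation–bromination, in which syn anti-Markovnikov Zr–H addition to the terminal alkyne gives the (E)-alkenylzirconocene and NBS cleaves C–Zr with retention to the (E)-bromoalkene; the alkyl chlorides and the hindered secondary bromide are inert to both reagents.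

**Compound list**

1 | m-xylene (1,3-dimethylbenzene) | Cc1cccc(C)c1 | starting material
2 | 1,5-dimethylcyclohexa-1,4-diene | CC1=CCC=C(C)C1 | intermediate
3 | (1S,6R)-1,3-dimethyl-7-oxabicyclo[4.1.0]hept-3-ene | CC1=CC[C@H]2O[C@@]2(C)C1 | intermediate
4 | trimethyl{[(4-methylphenyl)sulfonyl]ethynyl}silane | Cc1ccc(cc1)S(=O)(=O)C#C[Si](C)(C)C | starting material
5 | (1R,6S)-4,6-dimethyl-6-[(trimethylsilyl)ethynyl]cyclohex-3-en-1-ol (not isolated) | CC1=CC[C@@H](O)[C@](C)(C#C[Si](C)(C)C)C1 | intermediate
6 | (1R,6S)-6-ethynyl-4,6-dimethylcyclohex-3-en-1-ol | CC1=CC[C@@H](O)[C@](C)(C#C)C1 | intermediate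
7 | (4S,5S)-4-bromo-5-ethynyl-1,5-dimethylcyclohex-1-ene | CC1=CC[C@H](Br)[C@](C)(C#C)C1 | intermediate
8 | (1R,3S,4S,6S)-4-bromo-3-ethynyl-1,3-dimethyl-7-oxabicyclo[4.1.0]heptane | C[C@]12O[C@H]1C[C@H](Br)[C@](C)(C#C)C2 | intermediate
9 | (1S,2S,4R,5S)-2-bromo-4,5-dichloro-1-ethynyl-1,5-dimethylcyclohexane | C[C@]1(Cl)C[C@@](C)(C#C)[C@@H](Br)C[C@H]1Cl | intermediate
10 | chlorobis(cyclopentadienyl){(E)-2-[(1S,2S,4R,5S)-2-bromo-4,5-dichloro-1,5-dimethylcyclohexyl]ethenyl}zirconium (not isolated; cyclopentadienyl rings drawn σ-bonded) | C[C@]1(Cl)C[C@@](C)(/C=C/[Zr](Cl)(C2C=CC=C2)C2C=CC=C2)[C@@H](Br)C[C@H]1Cl | intermediate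
11 | (1S,2S,4R,5S)-2-bromo-1-[(E)-2-bromoethenyl]-4,5-dichloro-1,5-dimethylcyclohexane | C[C@]1(Cl)C[C@@](C)(/C=C/Br)[C@@H](Br)C[C@H]1Cl | target

**Step count and risks**

Total step count: 7. Longest linear sequence: 7 steps (fully linear from 1; 4 is purchased).

Three steps most likely to fail:

Step 3 (the proposed new radical alkynylation). Risks are chlorohydrin formation from collidinium chloride, disproportionation of the tertiary radical to an allylic alcohol, and modest trans selectivity. The fallback uses known polar chemistry, sets out from 3 and comes back to the route at 5. Compound 3 is treated in toluene at 0 °C with 2.5 equiv of Et2Al–C≡C–SiMe3, made from trimethylsilylacetylene, n-BuLi and Et2AlCl. One alane activates the oxirane oxygen and a second delivers the alkynyl group to the tertiary carbon from the opposite face (Lewis-acid-assisted anti opening of an epoxide by an alkynylalane). This gives 5, which is desilylated to 6 as in the route. New compounds on the way: none F0.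

Step 4 (inversion at a carbinol next to a quaternary carbon). Risks are elimination to the diene and slow displacement. The fallback sets out from 6 and comes back at 7. It replaces the in-situ oxyphosphonium by a discrete sulfonate: Tf2O and pyridine in CH2Cl2 at −30 °C give (1R,6S)-6-ethynyl-4,6-dimethylcyclohex-3-en-1-yl trifluoromethanesulfonate F1. This is used cold and crude and displaced with LiBr in THF–DMPU at −20 to 0 °C (SN2, inversion) to give 7.

Step 6 (one-flask double inversion on a trisubstituted epoxide). Risks are elimination to an allylic chloride and loss of stereochemistry at the tertiary centre. The fallback sets out from 8 and comes back at 9, separating the two C–Cl bond formations. HCl (1 M in Et2O) in CH2Cl2 at −78 °C opens the protonated oxirane at the tertiary carbon (trans-diaxial, Markovnikov) to the chlorohydrin (1S,2S,4S,5S)-5-bromo-2-chloro-4-ethynyl-2,4-dimethylcyclohexan-1-ol F2. SOCl2 and pyridine in CH2Cl2 at 0 °C to rt then convert the secondary alcohol by way of its chlorosulfite into the chloride with inversion, giving 9.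

**Further compounds**

F0 | step 3 | none | none
F1 | step 4 | (1R,6S)-6-ethynyl-4,6-dimethylcyclohex-3-en-1-yl trifluoromethanesulfonate | CC1=CC[C@@H](OS(=O)(=O)C(F)(F)F)[C@](C)(C#C)C1
F2 | step 6 | (1S,2S,4S,5S)-5-bromo-2-chloro-4-ethynyl-2,4-dimethylcyclohexan-1-ol | C[C@]1(Cl)C[C@@](C)(C#C)[C@@H](Br)C[C@@H]1O
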